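All runs stem from a simulated flask with constants of no real substance, noise included.

Slowness comes first: after 2.50 d at 55 °C the alpha flask stands at 30.5% trapped intermediate and 18.4% target, so you have to decide how hot to run the next flask.

| flask | solid substrate | reagent | capture agent | temperature | remark | time |
|---|---|---|---|---|---|---|
| zeta | 0.060 M | 0.48 M (fed, over 50 min) | 0.036 M | 55 °C | run made earlier; the fed solution adds 0.25 times the starting volume |  |
| gamma | 0.24 M | 0.48 M (fed, over 50 min) | 0.036 M | 80 °C | run made earlier; the fed solution adds 0.25 times the starting volume |  |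
| alpha | 0.12 M | 0.48 M (fed, over 50 min) | 0.072 M | 55 °C | run made earlier; the fed solution adds 0.25 times the starting volume |  |
| ochre | 0.12 M | 0.480 M (fed, over 50 min) | 0.0360 M | 90 °C | the fed solution adds 0.25 times the starting volume | 4.0 d |
| blue | 0.12 M | 0.480 M (fed, over 50 min) | 0.0360 M | 100 °C | the fed solution adds 0.25 times the starting volume | 4.0 d |
| violet | 0.12 M | 0.480 M (fed, over 50 min) | 0.0360 M | 80 °C | the fed solution adds 0.25 times the starting volume | 4.0 d |
| red | 0.12 M | 0.480 M (fed, over 50 min) | 0.0360 M | 60 °C | the fed solution adds 0.25 times the starting volume | 4.0 d |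

zeta run (percent of the solid substrate charged)

| time / d | target / % | trapped intermediate / % | solid substrate / % |
|---|---|---|---|
| 0.208 | 1.1 | 0 | 0.5 |
| 0.625 | 5.0 | 4.4 | 0.4 |
| 1.04 | 10.6 | 8.7 | 0 |
| 1.67 | 15.0 | 15.2 | 0 |
| 2.50 | 21.3 | 18.6 | 0 |

gamma run (percent of the solid substrate charged)

| time / h | target / % | trapped intermediate / % | solid substrate / % |
|---|---|---|---|
| 2.00 | 2.1 | 0.9 | 73.9 |
| 3.00 | 5.0 | 1.8 | 68.1 |
| 6.00 | 6.6 | 0.9 | 53.2 |
| 12.0 | 7.9 | 6.8 | 44.0 |
| 20.0 | 9.0 | 10.0 | 39.3 |

alpha run (percent of the solid substrate charged)

| time / d | target / % | trapped intermediate / % | solid substrate / % |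
|---|---|---|---|
| 0.208 | 2.2 | 0.3 | 13.0 |
| 0.333 | 2.2 | 0.3 | 0.2 |
| 0.625 | 6.0 | 8.5 | 1.6 |
| 1.25 | 10.5 | 18.5 | 0 |
| 2.50 | 18.4 | 30.5 | 0 |

(scatter of a reading: 1 percentage point)

- every charge counts on the volume at the start, and the solution that is fed holds the whole dose
- solid, in amounts per volume of the solution: solid substrate
- the earlier runs were read with a standard deviation of 1 percentage point
- steps under discussion: solid substrate <-> starting material; capture agent + intermediate A -> trapped intermediate; intermediate A <-> intermediate B; intermediate A <-> target; starting material <-> intermediate A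
- at the start none of the solid substrate is in solution
- what has only dissolved of solid substrate counts as not reacted

* the flasks by share of target in all that became target or trapped intermediate, highest first, at 4.0 d (ochre / blue / violet / red)
* the same order at 5.0 h (ochre / blue / violet / red)
* the share of target in all that became target or trapped intermediate of the flask you put first, at 4.0 d
* the share of target in all that became target or trapped intermediate of the flask you put last, at 4.0 d

Start by counting what the capture agent can do. Each capture agent takes one intermediate A, so it is the limiting reagent of trapping. For ochre, blue, violet and red, its charge over the solid substrate charge is: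

ceiling = 30.0%

This capture ceiling is the fraction of the charge that trapped intermediate cannot pass. Now count turnovers of the agent. The gamma flask has a ceiling of 15.0%, so its trapped intermediate at 20.0 h means:

used in one span = 66.7%

The asked time holds 4.80 such spans, longer than gamma's last reading. At that pace, setting aside that gamma was charged with 0.24 M of solid substrate, violet keeps about 0.513% of its agent, and I take the hotter ochre and blue as no slower, so I put all three at the ceiling. Alpha used 50.8% in its span, and 1.60 spans at that pace, setting aside that alpha ran at 55 °C with 0.072 M of agent, give my estimate for red: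

agent left = 32.1%, trapped = 20.4%, below the ceiling

For target, I scale alpha's steady rise for red, and for violet I put gamma's flattening level on violet's smaller charge:

red: target 29.4%, share 59.0%

violet: target 18.0%, share 37.5%

So I would stay cool, with red first and share falling as the flasks get hotter.

The forecast differs. It gives blue > ochre > violet > red at the asked time and red > violet > ochre > blue at 5.0 h, with 65% for its first flask and 57% for its last, reasoning that once the agent is exhausted “further material can only go to target”.

The flasks give red > violet > ochre > blue, from 56.5% to 13.5%, and violet > red > ochre > blue at 5.0 h.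

    solid substrate ⇌ starting material, rate k1*(cs1 - [starting material]) while solid is left; crystals form when [starting material] > cs1 (solubility = 0.0630 M, k = 1.70 × 10⁻⁴ s⁻¹)
    capture agent + intermediate A → trapped intermediate (k = 2.30 × 10⁻⁴ M⁻¹ s⁻¹, Ea = 67.0 kJ mol⁻¹)
    intermediate A ⇌ intermediate B (K = 0.500, k = 6.30 × 10⁻⁴ s⁻¹, Ea = 105 kJ mol⁻¹, ΔH = −87.0 kJ mol⁻¹)
    intermediate A ⇌ target (K = 2.10, k = 1.00 × 10⁻⁵ s⁻¹, Ea = 121 kJ mol⁻¹, ΔH = −34.0 kJ mol⁻¹)
    starting material ⇌ intermediate A (K = 0.590, k = 1.60 × 10⁻⁴ s⁻¹, Ea = 97.0 kJ mol⁻¹, ΔH = −36.0 kJ mol⁻¹)
    (constants at 60 °C)

In blue, intermediate A and target relax towards each other, by that step alone, with a half-life of 0.0642 h, short against 4.0 d. Blue holds 30.0% trapped intermediate, with 0.019% of its agent left, and 4.69% target: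

target / (target + ceiling) = 13.5%

Charge blue's neighbour with 0.048 M of solid substrate, and the ceiling becomes 75.0%. That neighbour reaches 67.7% trapped intermediate with 9.67% of its agent left, and its share is 3.09%.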